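## Analysis of the target

The target 11 is a diaryl ketone in which one carbonyl carbon joins C2 of a 4,5-dichloro-1H-pyrrole to C1 of a benzene ring. Numbered from that acyl-bearing carbon, the benzene ring carries hydroxyl groups on C2 and C4, a 4-methylpentyl chain on C3, and hydrogen on C5 and C6. There is no stereocentre and no double-bond geometry, so the task is one of connectivity and regiochemistry only. The sensitive parts are the two C–Cl bonds on an N–H pyrrole (hydrogenolysis, strong reductants, halogen–metal exchange), the acidic N–H, and the electron-rich dihydroxybenzene (oxidation, multiple substitution). The difficulty lies in the four contiguous substituents on the benzene ring, and above all in the chain on C3. This carbon lies between the two oxygen-bearing carbons, and electrophilic substitution of a 1,3-dioxygenated benzene goes to C4 and C6 instead. The strategy rests on this O–C–O triad at C2, C3 and C4. An aryne that already carries one oxygen as a methoxy group can take up the second oxygen and the first chain carbon, as an acyl carbon, on its two triple-bond carbons in one step. Once the chain carbonyl has been reduced and both oxygens are methyl ethers, the ring is symmetric, so the pyrrolyl ketone can enter at either of two equivalent positions.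

## Retrosynthetic reasoning

**11 to 10.** The two phenolic O–H groups of 11 are traced back to the methyl ethers of 10, (4,5-dichloro-1H-pyrrol-2-yl)[2,4-dimethoxy-3-(4-methylpentyl)phenyl]methanone. The two O–CH3 bonds are cut last because methyl ethers survive every earlier step, and a boron Lewis acid cleaves them without touching the C–Cl bonds, the N–H or the diaryl ketone. The forward step has to cleave both ethers, including the one para to the ketone, which is not assisted by chelation.

**10 to 7 and 9.** The bond between ring carbon C1 and the carbonyl carbon is cut. This gives 1,3-dimethoxy-2-(4-methylpentyl)benzene 7 and 4,5-dichloro-1H-pyrrole-2-carbonyl chloride 9, which comes in one step from the commercial acid 8. The cut is made on the benzene side because 7 is symmetric and electron-rich: its only activated positions, C4 and C6, are equivalent, and C5 is meta to both ethers. A cut on the pyrrole side would require a nucleophilic dichloropyrrole and would raise a regiochemical question on that ring. The forward reaction is an electrophilic acylation ortho to one methoxy group and para to the other.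

**7 to 6.** One O–CH3 bond is cut to give 3-methoxy-2-(4-methylpentyl)phenol 6. The aryne step delivers one oxygen free and one as a methyl ether. Capping the free one costs one step but prevents acylation on oxygen and creates the symmetry used in the acylation.

**6 to 5.** The benzylic CH2 is traced back to the ketone of 1-(2-hydroxy-6-methoxyphenyl)-4-methylpentan-1-one 5. The chain carbon arrives at the acyl oxidation level and is reduced at this early stage, when 5 holds only one carbonyl and no C–Cl bond, so the deoxygenation has no competing site.

**5 to 1 and 2.** Two adjacent bonds are cut in 5: the aryl C–O bond of the phenol and the aryl C–C bond to the acyl carbon. Together they correspond to the acyl C–O bond of 4-methylpentanoic acid 2. The two ring carbons are the triple-bond carbons of 3-methoxybenzyne 3, released by a fluoride source from the commercial silylaryl triflate 1; the aryl anion 4 is the intermediate that transfers the acyl group. This disconnection is preferred because it builds the whole O–C–O pattern in one operation from two purchasable compounds. The forward step has to place oxygen on the aryne carbon remote from the methoxy group and the acyl group on the carbon next to it, and the acyl transfer within 4 has to outrun protonation.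

## Alternatives that were turned down

**Alternative 1:** Michael–Claisen construction of the benzene ring.
- Disconnection: the benzene ring is opened at C1–C6 and C3–C4. This leads to the open-chain diketone A2, 1-[4,5-dichloro-1-(2-trimethylsilylethoxymethyl)pyrrol-2-yl]-8-methylnonane-1,3-dione, and a three-carbon acrylate ester.
- Forward key step: the central carbon of A2 adds to the acrylate (Michael), and the chain-bearing α-carbon then closes onto the ester (Claisen). The product is A1, 4-[4,5-dichloro-1-(2-trimethylsilylethoxymethyl)pyrrole-2-carbonyl]-2-(4-methylpentyl)cyclohexane-1,3-dione. Dehydrogenation to the aromatic ring and removal of the nitrogen protecting group follow.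
- For: every ring substituent is placed by connectivity, no aromatic substitution is needed, and the aryl–carbonyl bond exists from the start.
- Against: the Claisen closure must use the less acidic α-carbon while the doubly activated carbon still holds a proton. A second Michael addition at that carbon competes. The triketone A1 is open to retro-Claisen cleavage. The aromatisation must be done beside two C–Cl bonds, which excludes hot palladium-on-carbon dehydrogenation. A protecting group must be put on and taken off, and A2 itself needs a crossed Claisen condensation.
- Comparison: this route is stronger in that it avoids the acylation with an N–H pyrrole acid chloride. The chosen strategy offers a prefabricated ring, six steps, and a symmetric arene that makes the acylation unambiguous.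

**Alternative 2:** Chlorovinamidinium annulation of the pyrrole.
- Disconnection: the pyrrole is cut at N–C5 and C2–C3. This gives the α-amino ketone A4, 2-amino-1-[2,4-dimethoxy-3-(4-methylpentyl)phenyl]ethan-1-one, and the vinamidinium salt A5, 2-chloro-1,3-bis(dimethylamino)trimethinium hexafluorophosphate.
- Forward key step: the amine of A4 displaces one amino terminus of A5, and the ketone α-carbon closes onto the remaining iminium carbon. The product is A3, (4-chloro-1H-pyrrol-2-yl)[2,4-dimethoxy-3-(4-methylpentyl)phenyl]methanone, with the C4 chlorine in place.
- For: the conditions are mild, the first chlorine is placed without ambiguity, and the acid chloride 9 is not needed.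
- Against: the hard part of the target, the chain between the two oxygens, is not addressed. A4 still has to be made from an arene such as 7, by a haloacylation and an amination, and α-amino ketones condense with themselves. The second chlorine must be introduced late by electrophilic chlorination, which has to distinguish pyrrole C5 from pyrrole C3 and from the activated benzene C5.
- Comparison: this route is stronger in avoiding the Lewis-acid acylation with an N–H pyrrole. The chosen strategy buys both chlorines already in place in 8 and needs at least three fewer steps after 7.

**Alternative 3:** Benzannulation of a siloxyalkyne with a diazo enone.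
- Disconnection: four ring C–C bonds of the benzene are cut. This gives the siloxyalkyne A7, triisopropyl[(6-methylhept-1-yn-1-yl)oxy]silane, and the diazo enone A8, ethyl (E)-5-diazo-4-oxopent-2-enoate.
- Forward key step: photochemical Wolff rearrangement of A8 gives the vinylketene A9, ethyl (E)-5-oxopenta-2,4-dienoate. A9 adds (2+2) to A7, and 4π opening, 6π closure and tautomerisation follow. The product is A6, ethyl 2-hydroxy-3-(4-methylpentyl)-4-(triisopropylsilyloxy)benzoate.
- For: hydroxyl, chain, siloxy and ester are placed on adjacent carbons purely by the connectivity of the partners. The two oxygens are differentiated, and the future ketone carbon is already on the ring.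
- Against: A7 needs several steps of ynolate chemistry. A8 joins a diazo group to an electron-poor alkene and is prone to dipolar cycloaddition with itself. The photochemical step is hard to scale. The ester of A6 must still be turned into the dichloropyrrolyl ketone, which calls for an N-protected, C-metalated dichloropyrrole.
- Comparison: this route is stronger on regiochemical certainty and on differentiation of the oxygens. The chosen strategy does not need that differentiation, because the symmetry of 7 serves the same purpose, and it forms its two key bonds from two commercial compounds in one step.

Key step: step 1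

Remark on the chemistry: an acid chloride would acylate the free phenol of 6 on oxygen first, so 6 is capped as its methyl ether before the acylation; this adds one step to the shortest conceivable sequence.

## Route

Step 1
Reactants: 1 3-methoxy-2-(trimethylsilyl)phenyl trifluoromethanesulfonate; 2 4-methylpentanoic acid
Product: 5 1-(2-hydroxy-6-methoxyphenyl)-4-methylpentan-1-one, via 3-methoxybenzyne 3 (not isolated), via aryl cesium ester 4 (not isolated)
Conditions: CsF (4 equiv), 2 (1.5 equiv), THF, 125 °C, sealed tube; aq NH4Cl
Reagents that add atoms: none
Why: Fluoride attacks the silicon of 1 and triflate leaves from the neighbouring carbon, which releases the aryne 3 gradually. The methoxy group beside the triple bond withdraws electron density through the σ-framework and distorts the aryne, so the carbon remote from it is the more electrophilic one; the cesium carboxylate formed from 2 and CsF therefore bonds through oxygen to that carbon. The aryl carbanion 4 that results sits beside the methoxy group, where it is inductively stabilised, and it attacks its own ester carbonyl (4-exo-trig) through a strained four-membered alkoxide that opens at once by C–O cleavage to the cesium phenoxide of 5; aqueous NH4Cl then gives 5. The net result is insertion of the aryne into the acyl C–O bond of the acid, with one aryl C–O and one aryl C–C bond formed on adjacent carbons; the closest known reaction type is the fluoride-induced acyl-transfer insertion of arynes from silylaryl triflates into carboxylic acids at elevated temperature, which gives ortho-hydroxyaryl ketones. No ring remains closed and no stereocentre is formed. Two selectivities are needed: the regiochemistry of addition, secured by the methoxy group as described, and acyl transfer in preference to protonation of 4, secured by the excess of CsF (the acid is present as carboxylate) and by the high temperature that the four-membered transition state demands. An excess of the inexpensive acid 2 keeps the carboxylate, not the phenoxide of 5, as the main trap for 3.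

Step 2
Reactants: 5 1-(2-hydroxy-6-methoxyphenyl)-4-methylpentan-1-one
Product: 6 3-methoxy-2-(4-methylpentyl)phenol
Conditions: Et3SiH (3 equiv), CF3CO2H, rt to 50 °C
Reagents that add atoms: none
Why: Ionic hydrogenation of an aryl ketone: protonation of the carbonyl, hydride transfer from silicon, ionisation of the benzylic alcohol to a cation stabilised by the two ortho oxygen donors, and a second hydride transfer. The phenol and the aryl methyl ether are inert to these conditions, and no C–Cl bond is present yet.

Step 3
Reactants: 6 3-methoxy-2-(4-methylpentyl)phenol
Product: 7 1,3-dimethoxy-2-(4-methylpentyl)benzene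
Conditions: MeI, K2CO3, acetone, reflux
Reagents that add atoms: iodomethane, CI
Why: Williamson ether synthesis on a phenoxide; the phenol is the only acidic and nucleophilic site. The product is symmetric, which removes any regiochemical question from the acylation.

Step 4
Reactants: 8 4,5-dichloro-1H-pyrrole-2-carboxylic acid
Product: 9 4,5-dichloro-1H-pyrrole-2-carbonyl chloride
Conditions: (COCl)2, DMF (cat.), CH2Cl2, 0 °C to rt; concentrate, use crude
Reagents that add atoms: oxalyl chloride, O=C(Cl)C(=O)Cl
Why: Acid chloride formation through the chloroiminium species from DMF and oxalyl chloride. The two chlorines and the carbonyl group deactivate the pyrrole ring towards self-acylation, and without base the N–H is not deprotonated, so ketene-type dimerisation is avoided.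

Step 5
Reactants: 7 1,3-dimethoxy-2-(4-methylpentyl)benzene; 9 4,5-dichloro-1H-pyrrole-2-carbonyl chloride
Product: 10 (4,5-dichloro-1H-pyrrol-2-yl)[2,4-dimethoxy-3-(4-methylpentyl)phenyl]methanone
Conditions: AlCl3 (2.5 equiv), CH2Cl2, 0 °C to rt; ice, aq HCl
Reagents that add atoms: none
Why: Friedel–Crafts acylation: the acylium ion from 9 attacks the ring carbon that is para to one methoxy group and ortho to the other. The two such carbons of 7 are equivalent by symmetry, and the remaining free carbon is meta to both ethers, so only one ketone can form. Any loss of the methyl group ortho to the new ketone under AlCl3 is harmless, because both ethers are cleaved in the next step.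

Step 6
Reactants: 10 (4,5-dichloro-1H-pyrrol-2-yl)[2,4-dimethoxy-3-(4-methylpentyl)phenyl]methanone
Product: 11 (4,5-dichloro-1H-pyrrol-2-yl)[2,4-dihydroxy-3-(4-methylpentyl)phenyl]methanone
Conditions: BBr3 (5 equiv), CH2Cl2, −78 °C to rt; then MeOH, H2O
Reagents that add atoms: none
Why: Lewis-acid cleavage of aryl methyl ethers: boron binds the ether oxygen and bromide attacks the methyl carbon (SN2). The ether ortho to the ketone reacts through a boron chelate and the other at room temperature; the pyrrole N–H, the C–Cl bonds and the diaryl ketone are inert.

## Compound list

1 | 3-methoxy-2-(trimethylsilyl)phenyl trifluoromethanesulfonate | COc1cccc(OS(=O)(=O)C(F)(F)F)c1[Si](C)(C)C | starting material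
2 | 4-methylpentanoic acid | CC(C)CCC(=O)O | starting material
3 | 3-methoxybenzyne (1-methoxycyclohexa-1,3-dien-5-yne) | COC1=CC=CC#C1 | intermediate
4 | [2-methoxy-6-(4-methylpentanoyloxy)phenyl]cesium | CC(C)CCC(=O)Oc1cccc(OC)c1[Cs] | intermediate
5 | 1-(2-hydroxy-6-methoxyphenyl)-4-methylpentan-1-one | CC(C)CCC(=O)c1c(O)cccc1OC | intermediate
6 | 3-methoxy-2-(4-methylpentyl)phenol | CC(C)CCCc1c(O)cccc1OC | intermediate
7 | 1,3-dimethoxy-2-(4-methylpentyl)benzene | CC(C)CCCc1c(OC)cccc1OC | intermediate
8 | 4,5-dichloro-1H-pyrrole-2-carboxylic acid | O=C(O)c1cc(Cl)c(Cl)[nH]1 | starting material
9 | 4,5-dichloro-1H-pyrrole-2-carbonyl chloride | O=C(Cl)c1cc(Cl)c(Cl)[nH]1 | intermediate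
10 | (4,5-dichloro-1H-pyrrol-2-yl)[2,4-dimethoxy-3-(4-methylpentyl)phenyl]methanone | CC(C)CCCc1c(OC)ccc(C(=O)c2cc(Cl)c(Cl)[nH]2)c1OC | intermediate
11 | (4,5-dichloro-1H-pyrrol-2-yl)[2,4-dihydroxy-3-(4-methylpentyl)phenyl]methanone | CC(C)CCCc1c(O)ccc(C(=O)c2cc(Cl)c(Cl)[nH]2)c1O | target

## Step count and risk

Total steps: 6. Longest linear sequence: 5 steps (steps 1, 2, 3, 5 and 6); step 4 is a one-step side branch.

**Step 1 (key step).** The most likely failure is protonation of the aryl anion 4 before it transfers the acyl group, by hydrogen difluoride or by an α-C–H of its own ester, so that only O-arylation occurs. A second aryne could also be consumed by the product phenoxide or by the ketone enolate. The fallback sets out from 2 and returns at 5.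
- Acid 2 would be converted with 1,1'-carbonyldiimidazole and N,O-dimethylhydroxylamine hydrochloride into N-methoxy-N,4-dimethylpentanamide F1.
- 1,3-Dimethoxybenzene would be lithiated between its two ether groups with n-BuLi in THF to give (2,6-dimethoxyphenyl)lithium F2.
- Addition of F2 to F1 would give 1-(2,6-dimethoxyphenyl)-4-methylpentan-1-one F3.
- One equivalent of BCl3 in CH2Cl2 at low temperature would remove a single methyl group through the six-membered boron chelate with the ketone and give 5.

**Step 2.** The ketone of 5 is chelated by the ortho hydroxyl and flanked by two ortho substituents. The reduction may therefore stall at the benzylic alcohol stage, or the benzylic cation may be intercepted by a second electron-rich arene (intermolecular alkylation). The fallback sets out from 5 and returns at 6.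
- Ethyl chloroformate and Et3N in THF would give ethyl 3-methoxy-2-(4-methylpentanoyl)phenyl carbonate F4.
- Aqueous NaBH4 would reduce the ketone, and the alkoxide would take over the carbonate and expel it, forming the ortho-quinone methide 5-methoxy-6-(4-methylpentylidene)cyclohexa-2,4-dien-1-one F5 in the flask.
- A second hydride would add to the exocyclic carbon of F5 to give 6.

**Step 5.** The acid chloride 9 carries a free N–H. It may lose HCl and oligomerise, or its acylium ion may be too strongly stabilised by the pyrrole, and tied up by AlCl3 at nitrogen, to attack 7 at a useful rate. The fallback reverses the polarity; it sets out from 7 and 8 and returns at 10.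
- N-Bromosuccinimide in MeCN would brominate 7 at its one type of activated position to give 1-bromo-2,4-dimethoxy-3-(4-methylpentyl)benzene F6.
- Acid 8 would be converted with 1,1'-carbonyldiimidazole and N,O-dimethylhydroxylamine hydrochloride into 4,5-dichloro-N-methoxy-N-methyl-1H-pyrrole-2-carboxamide F7.
- Bromine–lithium exchange on F6 with n-BuLi in THF at −78 °C would give [2,4-dimethoxy-3-(4-methylpentyl)phenyl]lithium F8.
- F8 would be added to F7 after the N–H proton of F7 has been removed with NaH; collapse of the chelated tetrahedral adduct on work-up would give 10.

**Step 6.** The ether para to the ketone is not chelated, and its oxygen is a poorer Lewis base because it is conjugated with the complexed carbonyl. Demethylation may therefore stop at the mono-ether, and forcing conditions may degrade the pyrrole. The fallback removes the late deprotection altogether; it sets out from 6 and 8 and returns at 11.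
- BBr3 in CH2Cl2 would demethylate 6 to 2-(4-methylpentyl)benzene-1,3-diol F9.
- F9 would be C-acylated directly with acid 8 in BF3·OEt2 at about 80 °C (Nencki-type acylation, directed ortho to one hydroxyl and para to the other), which would give 11 with no protecting group on the ring.

## Further compounds

F1 | step 1 | N-methoxy-N,4-dimethylpentanamide | CC(C)CCC(=O)N(C)OC
F2 | step 1 | (2,6-dimethoxyphenyl)lithium | COc1cccc(OC)c1[Li]
F3 | step 1 | 1-(2,6-dimethoxyphenyl)-4-methylpentan-1-one | CC(C)CCC(=O)c1c(OC)cccc1OC
F4 | step 2 | ethyl 3-methoxy-2-(4-methylpentanoyl)phenyl carbonate | CCOC(=O)Oc1cccc(OC)c1C(=O)CCC(C)C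
F5 | step 2 | 5-methoxy-6-(4-methylpentylidene)cyclohexa-2,4-dien-1-one | COC1=CC=CC(=O)C1=CCCC(C)C
F6 | step 5 | 1-bromo-2,4-dimethoxy-3-(4-methylpentyl)benzene | CC(C)CCCc1c(OC)ccc(Br)c1OC
F7 | step 5 | 4,5-dichloro-N-methoxy-N-methyl-1H-pyrrole-2-carboxamide | CON(C)C(=O)c1cc(Cl)c(Cl)[nH]1
F8 | step 5 | [2,4-dimethoxy-3-(4-methylpentyl)phenyl]lithium | CC(C)CCCc1c(OC)ccc([Li])c1OC
F9 | step 6 | 2-(4-methylpentyl)benzene-1,3-diol | CC(C)CCCc1c(O)cccc1O
A1 | alternative 1 | 4-[4,5-dichloro-1-(2-trimethylsilylethoxymethyl)pyrrole-2-carbonyl]-2-(4-methylpentyl)cyclohexane-1,3-dione | CC(C)CCCC1C(=O)CCC(C(=O)c2cc(Cl)c(Cl)n2COCC[Si](C)(C)C)C1=O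
A2 | alternative 1 | 1-[4,5-dichloro-1-(2-trimethylsilylethoxymethyl)pyrrol-2-yl]-8-methylnonane-1,3-dione | CC(C)CCCCC(=O)CC(=O)c1cc(Cl)c(Cl)n1COCC[Si](C)(C)C
A3 | alternative 2 | (4-chloro-1H-pyrrol-2-yl)[2,4-dimethoxy-3-(4-methylpentyl)phenyl]methanone | CC(C)CCCc1c(OC)ccc(C(=O)c2cc(Cl)c[nH]2)c1OC
A4 | alternative 2 | 2-amino-1-[2,4-dimethoxy-3-(4-methylpentyl)phenyl]ethan-1-one | CC(C)CCCc1c(OC)ccc(C(=O)CN)c1OC
A5 | alternative 2 | 2-chloro-1,3-bis(dimethylamino)trimethinium hexafluorophosphate | CN(C)C=C(Cl)C=[N+](C)C.F[P-](F)(F)(F)(F)F
A6 | alternative 3 | ethyl 2-hydroxy-3-(4-methylpentyl)-4-(triisopropylsilyloxy)benzoate | CCOC(=O)c1ccc(O[Si](C(C)C)(C(C)C)C(C)C)c(CCCC(C)C)c1O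
A7 | alternative 3 | triisopropyl[(6-methylhept-1-yn-1-yl)oxy]silane | CC(C)CCCC#CO[Si](C(C)C)(C(C)C)C(C)C
A8 | alternative 3 | ethyl (E)-5-diazo-4-oxopent-2-enoate | CCOC(=O)/C=C/C(=O)C=[N+]=[N-]
A9 | alternative 3 | ethyl (E)-5-oxopenta-2,4-dienoate | CCOC(=O)/C=C/C=C=O
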